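The runs are calculated on assumed constants; the scatter is artificial.

The rate constants of this flask are hidden, so I start from its readings.

- zeta: substrate 0.77 M; coupling partner 0.77 M; the very flask that is asked about, followed so far
- flask: substrate 0.77 M; coupling partner 0.770 M; time 3.0 h

zeta run (percent of the substrate charged)

| time / min | first product / % | substrate / % |
|---|---|---|
| 6.00 | 27 | 37 |
| 10.0 | 22 | 32 |
| 15.0 | 20 | 31 |
| 25.0 | 18 | 29 |
| 40.0 | 9 | 22 |
| 80.0 | 6 | 25 |

(scatter of a reading: 1.5 percentage points)

- a species is counted by the substrate in it: one side product counts as two
- what may be going on: coupling partner -> decomposed reagent; coupling partner + first product -> double product + by-product; coupling partner + other mono adduct -> double product + by-product; substrate + coupling partner -> other mono adduct + by-product; substrate + coupling partner -> first product + by-product; substrate + first product -> side product; first product <-> isomer of the product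

1. equivalents of coupling partner to substrate, everything else as given, that leave most first product at 3.0 h
2. the amount of first product then, in percent of the substrate charged
3. the amount of first product with the amounts as given

I suppose that late in the flask first product is lost by the step with substrate, one substrate for each first product. If I replace the curve of c(substrate) by its mean over the last two readings, 23.5 %, this loss becomes first order in c(first product), that is pseudo-first-order. The lifetime of first product, the time for a fall by a factor e at that mean, is then 98.7 min. To check the mean: if the 6 % of first product read at 80.0 min all went, substrate would lose as much, so its mean up to 3.0 h would sit lower by 3 percentage points. That stretches the lifetime to 113 min, and I commit to 2.48 % at 3.0 h. The weak link is the lifetime itself, which rests on a fall of 3 points between two readings, each with a scatter of 1.5 points.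

The forecast, which is not my reckoning, gives 3 % for the amounts as given, and 14 % at 1.6 equiv. Its ground for the optimum: “More partner should use up the substrate and stop the side-product drain”.

    coupling partner → decomposed reagent (k = 0.0710 min⁻¹)
    coupling partner + first product → double product + by-product (k = 0.140 M⁻¹ min⁻¹)
    coupling partner + other mono adduct → double product + by-product (k = 0.0810 M⁻¹ min⁻¹)
    substrate + coupling partner → other mono adduct + by-product (k = 0.210 M⁻¹ min⁻¹)
    substrate + coupling partner → first product + by-product (k = 0.310 M⁻¹ min⁻¹)
    substrate + first product → side product (k = 0.0210 M⁻¹ min⁻¹)
    first product ⇌ isomer of the product (K = 3.10, k = 0.0490 min⁻¹)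

The flask gives 6.51 % with the amounts as given, and 1.62 equiv of coupling partner gives the most first product, 8.50 %. Carried from the 40.0 min reading, 98.7 min gives 8.13 % at 50 min, where the same flask, read then, stands at 8.37 %. Carried from 3.0 h to 12 h, it gives 0.0274 %, where the same flask, read then, stands at 4.57 %. Reforged on this flask's stretch from 3.0 h to 30.0 h, the time for a fall by a factor e is 35.0 h. The flask has not come to rest at 3.0 h: at ten times the time, substrate has gone from 22.9 % to 7.53 %, side product from 15.1 % to 45.8 %, and first product stands at 3.01 %.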